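**Plan**

- Labels: An–C1(=O)–C2H(Ph)–C3H(CONHR)–C4(=O)–Ar′, with An = 4-methoxyphenyl, Ar′ = 2-hydroxy-4,6-dimethoxyphenyl, R = 4-benzamidobutyl; read from the SMILES, the target is the (2R,3R)-butanamide.
- Retrosynthesis: the phenol is masked as a benzyl ether, both ketones go back to carbinols, and the amide C–N bond is cut by tying the C1 oxygen to the amide carbon; this gives the five-membered lactone ring O–C(=O)–C3–C2–C1.
- This ring is the enabling feature: as a butenolide with a C2=C3 double bond it accepts phenyl at C2 and the C4 aryl carbinol at C3 in one operation, so the C2–Ph and C3–C4 bonds are cut together.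
- The butenolide is cut at C2=C3 (metathesis) and at its ester bond, back to (S)-anisyl vinyl carbinol from 4-methoxybenzaldehyde.
- Forward: vinylation, acryloylation and ring-closing metathesis form the only ring; phenyl and the aryl aldehyde are added across C2=C3; the amine opens the lactone; both carbinols are oxidised; the benzyl group is removed.
- Stereochemistry: ligand-controlled vinylation sets C1 as (S); C1 sends phenyl to the opposite ring face at C2, and phenyl sends the aldehyde to the opposite face at C3; C2 and C3 bear no acidic hydrogen until the late oxidation, which also erases C1.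

Key step: step 5

Assumption: the carbinol carbon created next to C3 in the key step is carried as a mixture of both configurations, because it is oxidised to the C4 ketone before the end.

**Route**

Step 1
Reactants: 1 4-methoxybenzaldehyde
Product: 2 (S)-1-(4-methoxyphenyl)prop-2-en-1-ol
Conditions: Zn(CH=CH2)2 (1.5 equiv; from CH2=CHMgBr and ZnCl2 in Et2O/THF, magnesium halide precipitated with 1,4-dioxane), (2S)-(−)-3-exo-(dimethylamino)isoborneol (5 mol%), toluene, 0 °C; aq NH4Cl
Reagents that add atoms: divinylzinc, C=C[Zn]C=C (prepared from vinylmagnesium bromide, C=C[Mg]Br)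
Why: Amino-alcohol-catalysed addition of a diorganozinc to an aromatic aldehyde is established for divinylzinc, and this ligand, which steers alkyl groups of dialkylzincs to the Si face of aryl aldehydes, should deliver vinyl to the same face and so set the (S)-carbinol centre.

Step 2
Reactants: 2 (S)-1-(4-methoxyphenyl)prop-2-en-1-ol
Product: 3 (S)-1-(4-methoxyphenyl)prop-2-en-1-yl prop-2-enoate
Conditions: acryloyl chloride (1.3 equiv), Et3N (1.5 equiv), DMAP (5 mol%), CH2Cl2, −20 → 0 °C
Reagents that add atoms: acryloyl chloride, C=CC(=O)Cl
Why: O-acylation of a secondary alcohol by an acid chloride under nucleophilic catalysis leaves the C–O bond intact, so the configuration is retained, and the cold basic medium suppresses ionisation or allylic transposition of the electron-rich benzylic ester.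

Step 3
Reactants: 3 (S)-1-(4-methoxyphenyl)prop-2-en-1-yl prop-2-enoate
Product: 4 (S)-5-(4-methoxyphenyl)furan-2(5H)-one
Conditions: second-generation Grubbs catalyst (H2IMes)(PCy3)Cl2Ru=CHPh (5 mol%), CH2Cl2 (0.01 M), 40 °C
Reagents that add atoms: none
Why: Ring-closing metathesis of allyl acrylates to 2(5H)-furanones is well precedented with this ruthenium carbene, ethene is lost as the five-membered ring closes between the two terminal alkenes, and the neutral medium leaves the acidic γ-hydrogen and hence the stereocentre untouched.

Step 4
Reactants: 5 2-hydroxy-4,6-dimethoxybenzaldehyde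
Product: 6 2-(benzyloxy)-4,6-dimethoxybenzaldehyde
Conditions: BnBr (1.2 equiv), K2CO3 (2 equiv), DMF, 60 °C
Reagents that add atoms: benzyl bromide, BrCc1ccccc1
Why: Williamson etherification, with gentle heating to overcome the hydrogen bond between phenol and aldehyde, masks the only acidic hydrogen of the aldehyde component as an ether that can later be removed without acid or base.

Step 5
Reactants: 4 (S)-5-(4-methoxyphenyl)furan-2(5H)-one; 7 phenylmagnesium bromide; 6 2-(benzyloxy)-4,6-dimethoxybenzaldehyde
Product: 10 (3R,4R,5S)-3-{[2-(benzyloxy)-4,6-dimethoxyphenyl](hydroxy)methyl}-5-(4-methoxyphenyl)-4-phenyldihydrofuran-2(3H)-one (both carbinol epimers), via bromomagnesium diphenylcuprate 8 (not isolated), via bromomagnesium lactone enolate 9 (not isolated)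
Conditions: 7 (2.4 equiv), CuBr·SMe2 (1.2 equiv), THF/Me2S, −40 °C; 4 added dropwise, −78 °C; then 6 (1.5 equiv), THF, −78 → −40 °C; aq NH4Cl
Reagents that add atoms: none
Why: Slow addition of 4 to the preformed cuprate 8 gives a copper–alkene π-complex at C2=C3, phenyl is transferred to C2 by oxidative addition and reductive elimination, and the bromomagnesium enolate 9 so formed adds through C3 to the carbonyl carbon of 6; this is the tandem conjugate addition–aldol trapping long used on butenolides for trans-disubstituted lignan lactones. No ring closes, the lactone serves only as a rigid template. C2 is controlled by the anisyl group on the neighbouring ring carbon C1, which blocks one face of the flat butenolide so that copper delivers phenyl trans to it, and C3 is controlled by this new phenyl group, which shields one face of the planar enolate so that the aldehyde enters trans; the carbinol carbon C4 forms without control, which is harmless because step 7 turns it into a ketone. The step needs 1,4- instead of 1,2-addition and must not remove the acidic γ-hydrogen at C1 (racemisation through the 2-oxyfuran), which the soft, weakly basic cuprate, the temperature of −78 °C and the inverse addition that never leaves 4 beside the enolate should secure. Bringing C4 in as an aldehyde instead of an acid derivative keeps C3 free of an acidic hydrogen, so the trans relation set here cannot be lost when the amine opens the lactone.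

Step 6
Reactants: 10 (3R,4R,5S)-3-{[2-(benzyloxy)-4,6-dimethoxyphenyl](hydroxy)methyl}-5-(4-methoxyphenyl)-4-phenyldihydrofuran-2(3H)-one; 11 N-(4-aminobutyl)benzamide
Product: 12 (2R,3R,4S)-N-(4-benzamidobutyl)-2-{[2-(benzyloxy)-4,6-dimethoxyphenyl](hydroxy)methyl}-4-hydroxy-4-(4-methoxyphenyl)-3-phenylbutanamide (both carbinol epimers)
Conditions: 11 (2 equiv), 2-hydroxypyridine (1 equiv), toluene, 70 °C; cold aq NaH2PO4 wash, crude used at once
Reagents that add atoms: none
Why: Aminolysis of a γ-lactone by an unhindered primary amine under bifunctional 2-pyridone catalysis is a standard route to γ-hydroxy amides, proceeds by acyl–oxygen cleavage so that C1 keeps its configuration, and cannot disturb C2 or C3 because neither is more than an ordinary alkyl or amide α-carbon at this stage.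

Step 7
Reactants: 12 (2R,3R,4S)-N-(4-benzamidobutyl)-2-{[2-(benzyloxy)-4,6-dimethoxyphenyl](hydroxy)methyl}-4-hydroxy-4-(4-methoxyphenyl)-3-phenylbutanamide
Product: 13 (2R,3R)-N-(4-benzamidobutyl)-2-[2-(benzyloxy)-4,6-dimethoxybenzoyl]-4-(4-methoxyphenyl)-4-oxo-3-phenylbutanamide
Conditions: Dess–Martin periodinane (3 equiv), NaHCO3, CH2Cl2, 0 °C → rt
Reagents that add atoms: none
Why: Dess–Martin oxidation should convert both secondary benzylic carbinols (both epimers converging) into ketones under buffered, near-neutral conditions of the kind that oxidise aldol adducts to β-keto carbonyl compounds without loss of the α-stereocentre, so C2 and C3 become acidic only here and meet no base afterwards.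

Step 8
Reactants: 13 (2R,3R)-N-(4-benzamidobutyl)-2-[2-(benzyloxy)-4,6-dimethoxybenzoyl]-4-(4-methoxyphenyl)-4-oxo-3-phenylbutanamide
Product: 14 (2R,3R)-N-(4-benzamidobutyl)-2-(2-hydroxy-4,6-dimethoxybenzoyl)-4-(4-methoxyphenyl)-4-oxo-3-phenylbutanamide (CNP0208962.1)
Conditions: H2 (1 atm), 10% Pd/C, EtOAc, rt
Reagents that add atoms: none
Why: Hydrogenolysis of an aryl benzyl ether over palladium on carbon is neutral and should be faster than reduction of the electron-rich anisyl ketone or the hindered C4 ketone, so the phenol is freed without epimerising C2 or C3.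

**Compound list**

1 | 4-methoxybenzaldehyde | COc1ccc(C=O)cc1 | starting material
2 | (S)-1-(4-methoxyphenyl)prop-2-en-1-ol | COc1ccc([C@@H](O)C=C)cc1 | intermediate
3 | (S)-1-(4-methoxyphenyl)prop-2-en-1-yl prop-2-enoate | COc1ccc([C@@H](OC(=O)C=C)C=C)cc1 | intermediate
4 | (S)-5-(4-methoxyphenyl)furan-2(5H)-one | COc1ccc([C@H]2OC(=O)C=C2)cc1 | intermediate
5 | 2-hydroxy-4,6-dimethoxybenzaldehyde | COc1cc(O)c(C=O)c(OC)c1 | starting material
6 | 2-(benzyloxy)-4,6-dimethoxybenzaldehyde | COc1cc(OC)c(C=O)c(OCc2ccccc2)c1 | intermediate
7 | phenylmagnesium bromide | Br[Mg]c1ccccc1 | starting material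
8 | bromomagnesium diphenylcuprate | c1ccccc1[Cu-]c1ccccc1.[Mg+]Br | intermediate (not isolated)
9 | bromomagnesium enolate of (4R,5S)-5-(4-methoxyphenyl)-4-phenyldihydrofuran-2(3H)-one | COc1ccc([C@H]2OC(O[Mg]Br)=C[C@@H]2c2ccccc2)cc1 | intermediate (not isolated)
10 | (3R,4R,5S)-3-{[2-(benzyloxy)-4,6-dimethoxyphenyl](hydroxy)methyl}-5-(4-methoxyphenyl)-4-phenyldihydrofuran-2(3H)-one, both carbinol epimers | COc1ccc([C@H]2OC(=O)[C@@H](C(O)c3c(OCc4ccccc4)cc(OC)cc3OC)[C@@H]2c2ccccc2)cc1 | intermediate
11 | N-(4-aminobutyl)benzamide | NCCCCNC(=O)c1ccccc1 | starting material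
12 | (2R,3R,4S)-N-(4-benzamidobutyl)-2-{[2-(benzyloxy)-4,6-dimethoxyphenyl](hydroxy)methyl}-4-hydroxy-4-(4-methoxyphenyl)-3-phenylbutanamide, both carbinol epimers | COc1ccc([C@@H](O)[C@@H](c2ccccc2)[C@@H](C(=O)NCCCCNC(=O)c2ccccc2)C(O)c2c(OCc3ccccc3)cc(OC)cc2OC)cc1 | intermediate
13 | (2R,3R)-N-(4-benzamidobutyl)-2-[2-(benzyloxy)-4,6-dimethoxybenzoyl]-4-(4-methoxyphenyl)-4-oxo-3-phenylbutanamide | COc1ccc(C(=O)[C@@H](c2ccccc2)[C@@H](C(=O)NCCCCNC(=O)c2ccccc2)C(=O)c2c(OCc3ccccc3)cc(OC)cc2OC)cc1 | intermediate
14 | (2R,3R)-N-(4-benzamidobutyl)-2-(2-hydroxy-4,6-dimethoxybenzoyl)-4-(4-methoxyphenyl)-4-oxo-3-phenylbutanamide | COc1ccc(C(=O)[C@@H](c2ccccc2)[C@@H](C(=O)NCCCCNC(=O)c2ccccc2)C(=O)c2c(O)cc(OC)cc2OC)cc1 | target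

**Step count**

Total: 8 steps. Longest linear sequence: 7 steps (steps 1, 2, 3, 5, 6, 7, 8).

**Steps most likely to fail**

Step 5. Capture of the enolate by the hindered, electron-rich aldehyde may be slow or may revert in the presence of copper and magnesium salts, so that only the protonated conjugate adduct is recovered, and leftover phenylcopper may consume aldehyde. The fallback separates the two bond formations and sets out from 4. Addition of 4 to cuprate 8 followed by a proton quench should give (4R,5S)-5-(4-methoxyphenyl)-4-phenyldihydrofuran-2(3H)-one F1, which is isolated. Deprotonation with lithium diisopropylamide (THF, −78 °C) gives the copper-free lithium lactone enolate F2. This enolate is combined with 6, again trans to phenyl, and the route is rejoined at 10.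

Step 6. The hindered lactone may open incompletely, and the γ-hydroxy amide may close back to the lactone with loss of the amine on heating or concentration. The fallback sets out from 10 and raises the reactivity of the lactone before the amine is introduced. Dess–Martin oxidation of the side-chain carbinol should give (3R,4R,5S)-3-[2-(benzyloxy)-4,6-dimethoxybenzoyl]-5-(4-methoxyphenyl)-4-phenyldihydrofuran-2(3H)-one F3, whose lactone carbonyl is activated by the adjacent aroyl group and whose acidic C3 hydrogen lets the aroyl group rest trans to phenyl. Amine 11 should open it at room temperature (2-hydroxypyridine, THF) to (2R,3R,4S)-N-(4-benzamidobutyl)-2-[2-(benzyloxy)-4,6-dimethoxybenzoyl]-4-hydroxy-4-(4-methoxyphenyl)-3-phenylbutanamide F4. A second Dess–Martin oxidation of the remaining carbinol rejoins the route at 13. This variant exposes an acidic C3 hydrogen to the amine and is therefore held in reserve.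

Step 1. Unselective background addition by vinylzinc species that still carry magnesium halide would erode the enantiomeric purity, which no later step can restore. The fallback sets out from 1 and replaces catalyst control by a resolution. Vinylmagnesium bromide (THF, 0 °C) gives racemic 1-(4-methoxyphenyl)prop-2-en-1-ol F5. Lipase-catalysed acetylation (Candida antarctica lipase B, vinyl acetate, hexane, rt) should, following the usual preference of lipases for secondary aryl carbinols, convert the (R)-enantiomer into (R)-1-(4-methoxyphenyl)prop-2-en-1-yl acetate F6. The unreacted (S)-alcohol is separated by chromatography and rejoins the route as 2.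

Further compounds
F1 | step 5 | (4R,5S)-5-(4-methoxyphenyl)-4-phenyldihydrofuran-2(3H)-one | COc1ccc([C@H]2OC(=O)C[C@@H]2c2ccccc2)cc1
F2 | step 5 | lithium enolate of (4R,5S)-5-(4-methoxyphenyl)-4-phenyldihydrofuran-2(3H)-one | COc1ccc([C@H]2OC(O[Li])=C[C@@H]2c2ccccc2)cc1
F3 | step 6 | (3R,4R,5S)-3-[2-(benzyloxy)-4,6-dimethoxybenzoyl]-5-(4-methoxyphenyl)-4-phenyldihydrofuran-2(3H)-one | COc1ccc([C@H]2OC(=O)[C@@H](C(=O)c3c(OCc4ccccc4)cc(OC)cc3OC)[C@@H]2c2ccccc2)cc1
F4 | step 6 | (2R,3R,4S)-N-(4-benzamidobutyl)-2-[2-(benzyloxy)-4,6-dimethoxybenzoyl]-4-hydroxy-4-(4-methoxyphenyl)-3-phenylbutanamide | COc1ccc([C@@H](O)[C@@H](c2ccccc2)[C@@H](C(=O)NCCCCNC(=O)c2ccccc2)C(=O)c2c(OCc3ccccc3)cc(OC)cc2OC)cc1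
F5 | step 1 | racemic 1-(4-methoxyphenyl)prop-2-en-1-ol | COc1ccc(C(O)C=C)cc1
F6 | step 1 | (R)-1-(4-methoxyphenyl)prop-2-en-1-yl acetate | COc1ccc([C@H](OC(C)=O)C=C)cc1
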